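## Retrosynthetic overview

1. Target 11 comes from hydroxy ester 9 by ester reduction; 9 comes from racemic α-keto ester 8 by one dynamic kinetic reduction that sets C-2 and C-3 together.
2. Key disconnection C-2–C-3: a glyoxylate acyl anion (Breslow intermediate of 5) is joined to the bis(indolyl)methyl cation carbon, two carbons that are both electrophilic by nature.
3. The cation is stored as cyclic ether 4, made from tryptophol 1 and indole-3-carboxaldehyde 2 by an oxa-Pictet–Spengler reaction; its ring opening in the C–C bond-forming step releases the hydroxyethyl chain, so no protecting group is needed.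
4. Rings: both indole rings are bought; the only ring formed is the temporary pyran ring (step 1), which is opened again in step 2.

Assumption: the target is (2S,3S) as read from the given SMILES; acids, bases, catalysts and solvents carry no compound number.

## Route

Step 1
Reactants: 1 tryptophol, 2-(1H-indol-3-yl)ethanol; 2 indole-3-carboxaldehyde
Product: 4 (±)-1-(1H-indol-3-yl)-1,3,4,9-tetrahydropyrano[3,4-b]indole, via hemiacetal 3 (not isolated)
Conditions: p-TsOH·H2O (10 mol %), 4 Å MS, MeCN, 50 °C, 2 (1.2 equiv); Et3N quench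
Reagents that add atoms: none
Why: oxa-Pictet–Spengler reaction, in which hemiacetal 3 loses water to an indole-stabilised oxocarbenium ion that is captured intramolecularly by C-2 of the tryptophol indole; the new stereocentre is racemic and is erased in step 2.

Step 2
Reactants: 4 (±)-1-(1H-indol-3-yl)-1,3,4,9-tetrahydropyrano[3,4-b]indole; 5 ethyl glyoxylate
Product: 8 (±)-ethyl 3-[3-(2-hydroxyethyl)-1H-indol-2-yl]-3-(1H-indol-3-yl)-2-oxopropanoate (keto/enol mixture), via Breslow intermediate 6 (not isolated), via azafulvene 7 (not isolated)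
Conditions: 2-(pentafluorophenyl)-6,7-dihydro-5H-pyrrolo[2,1-c][1,2,4]triazol-2-ium tetrafluoroborate (20 mol %), 2-ClC6H4CO2Na (20 mol %), 4 Å MS, CH2Cl2, 23 °C, argon; 5 (1.5 equiv, freshly cracked) added over 4 h
Reagents that add atoms: none
Why: Proposed new method: the carboxylate frees the triazolylidene, and the 2-chlorobenzoic acid so formed ionises the doubly indolyl-activated C–O bond of 4 to azafulvene 7 (or its N-protonated bis(indolyl)methylium form); the carbene turns 5 into Breslow intermediate 6, whose acyl anion carbon adds to the exocyclic carbon of 7, and collapse of the adduct releases the carbene and gives 8 with the hydroxyethyl chain set free; the closest known reaction types are the carbene-catalysed coupling of aldehydes with 3-(1-arylsulfonylalkyl)indoles, the glyoxylate Stetter reaction and cooperative carbene/carboxylic acid catalysis.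

Step 3
Reactants: 8 (±)-ethyl 3-[3-(2-hydroxyethyl)-1H-indol-2-yl]-3-(1H-indol-3-yl)-2-oxopropanoate
Product: 9 ethyl (2S,3S)-2-hydroxy-3-[3-(2-hydroxyethyl)-1H-indol-2-yl]-3-(1H-indol-3-yl)propanoate
Conditions: RuCl(TsDPEN)(p-cymene) (2 mol %, of the enantiomeric series that gives 9), HCO2H/Et3N (5:2), DMF, 40 °C, argon
Reagents that add atoms: none
Why: Noyori–Ikariya asymmetric transfer hydrogenation with dynamic kinetic resolution, a known process for β-aryl α-keto esters: the doubly benzylic C-3–H epimerises quickly through the enol, the chosen enantiomer of the ruthenium hydride attacks the ketone face that gives the (2S) alcohol (flat ester where the aryl group of an aryl ketone sits, bulky diarylmethyl group in the open space), and the (3S) epimer reacts faster because only it can place the bulkier and more electron-poor 3-substituted indol-2-yl group anti to the incoming hydride with H next to the ester (Felkin–Anh), so both stereocentres are set here as the (2S,3S) pair.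

Step 4
Reactants: 9 ethyl (2S,3S)-2-hydroxy-3-[3-(2-hydroxyethyl)-1H-indol-2-yl]-3-(1H-indol-3-yl)propanoate
Product: 11 Colletotryptin B, (2S,3S)-3-[3-(2-hydroxyethyl)-1H-indol-2-yl]-3-(1H-indol-3-yl)propane-1,2-diol, via hydroxy aldehyde 10 (not isolated)
Conditions: LiBH4 (4 equiv), THF, 0 → 23 °C; then H2O
Reagents that add atoms: none
Why: borohydride reduction of an α-hydroxy ester to the 1,2-diol through aldehyde 10; neither C-2 (held as a borate alkoxide) nor C-3 (no longer next to a carbonyl after step 3) can epimerise, so the (2S,3S) configuration is carried into the target.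

## Compound list

1 | tryptophol, 2-(1H-indol-3-yl)ethanol | OCCc1c[nH]c2ccccc12 | starting material
2 | indole-3-carboxaldehyde | O=Cc1c[nH]c2ccccc12 | starting material
3 | (1H-indol-3-yl)[2-(1H-indol-3-yl)ethoxy]methanol, racemic hemiacetal | OC(OCCc1c[nH]c2ccccc12)c1c[nH]c2ccccc12 | intermediate
4 | (±)-1-(1H-indol-3-yl)-1,3,4,9-tetrahydropyrano[3,4-b]indole | C1(c2c[nH]c3ccccc23)OCCc2c1[nH]c1ccccc21 | intermediate
5 | ethyl glyoxylate | CCOC(=O)C=O | starting material
6 | Breslow intermediate, ethyl 2-hydroxy-2-[2-(pentafluorophenyl)-6,7-dihydro-2H-pyrrolo[2,1-c][1,2,4]triazol-3(5H)-ylidene]acetate | CCOC(=O)C(O)=C1N(c2c(F)c(F)c(F)c(F)c2F)N=C2CCCN12 | intermediate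
7 | azafulvene, 2-[2-(3H-indol-3-ylidenemethyl)-1H-indol-3-yl]ethanol | OCCc1c(C=C2C=Nc3ccccc23)[nH]c2ccccc12 | intermediate
8 | (±)-ethyl 3-[3-(2-hydroxyethyl)-1H-indol-2-yl]-3-(1H-indol-3-yl)-2-oxopropanoate | OCCc1c(C(c2c[nH]c3ccccc23)C(=O)C(=O)OCC)[nH]c2ccccc12 | intermediate
9 | ethyl (2S,3S)-2-hydroxy-3-[3-(2-hydroxyethyl)-1H-indol-2-yl]-3-(1H-indol-3-yl)propanoate | OCCc1c([C@H](c2c[nH]c3ccccc23)[C@H](O)C(=O)OCC)[nH]c2ccccc12 | intermediate
10 | (2S,3S)-2-hydroxy-3-[3-(2-hydroxyethyl)-1H-indol-2-yl]-3-(1H-indol-3-yl)propanal | OCCc1c([C@H](c2c[nH]c3ccccc23)[C@H](O)C=O)[nH]c2ccccc12 | intermediate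
11 | Colletotryptin B, (2S,3S)-3-[3-(2-hydroxyethyl)-1H-indol-2-yl]-3-(1H-indol-3-yl)propane-1,2-diol | OCCc1c([C@H](c2c[nH]c3ccccc23)[C@H](O)CO)[nH]c2ccccc12 | target

## Step count and risks

Total step count: 4. Longest linear sequence: 4 steps (1 and 2 → 4 → 8 → 9 → 11).

Steps most likely to fail, in order:

First, step 2. It has no direct precedent: the stabilised cation may be too weak an electrophile for the ester-stabilised Breslow intermediate, the carbene may be held back as an adduct with the cation, and glyoxylate may self-condense. The fallback sets out from 4 and comes back at 8, using a stoichiometric glyoxylate acyl anion equivalent in place of the catalytic one. Ethyl nitroacetate is heated with 4 in toluene at 90 °C, where it opens the pyran ring as in a gramine alkylation and gives ethyl 3-[3-(2-hydroxyethyl)-1H-indol-2-yl]-3-(1H-indol-3-yl)-2-nitropropanoate F1. A Nef reaction of its nitronate (NaOMe, MeOH, then aqueous TiCl3 buffered with NH4OAc, 0 → 23 °C) then turns the nitro-bearing carbon into the ketone of 8.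

Second, step 3. The diastereoselectivity rests on the catalyst telling two indolyl groups apart at the labile C-3, and 8 may sit as a seven-membered hemiketal with its own hydroxyethyl group. The absolute sense at C-2 must be checked (Mosher ester, rotation of 11); the ligand enantiomer is chosen to deliver the (2S) alcohol. The fallback sets out from 8 and comes back at 9. The primary alcohol is first silylated (TBDPSCl, imidazole, DMF) to ethyl 3-{3-[2-(tert-butyldiphenylsilyloxy)ethyl]-1H-indol-2-yl}-3-(1H-indol-3-yl)-2-oxopropanoate F2. This cannot form the hemiketal and carries a much larger ortho substituent on the indol-2-yl group, which fixes that group as the anti substituent. The same transfer hydrogenation then gives ethyl (2S,3S)-3-{3-[2-(tert-butyldiphenylsilyloxy)ethyl]-1H-indol-2-yl}-2-hydroxy-3-(1H-indol-3-yl)propanoate F3, and Bu4NF in THF returns 9.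

Third, step 1. Indole-3-carboxaldehyde is a vinylogous amide and a poor electrophile, and the product ether ionises under the same acid, so a second tryptophol can add to give a tris(indolyl)methane. The fallback sets out from 2 and comes back at 4. Boc2O with catalytic DMAP in MeCN gives tert-butyl 3-formyl-1H-indole-1-carboxylate F4, which behaves as an ordinary aryl aldehyde. Its oxa-Pictet–Spengler reaction with 1 (p-TsOH·H2O 5 mol %, CH2Cl2, 23 °C) gives tert-butyl 3-(1,3,4,9-tetrahydropyrano[3,4-b]indol-1-yl)-1H-indole-1-carboxylate F5, which does not ionise under these conditions. K2CO3 in MeOH at 60 °C then removes the Boc group to give 4.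

Further compounds
F1 | step 2 | ethyl 3-[3-(2-hydroxyethyl)-1H-indol-2-yl]-3-(1H-indol-3-yl)-2-nitropropanoate (diastereomer mixture) | OCCc1c(C(c2c[nH]c3ccccc23)C(C(=O)OCC)[N+](=O)[O-])[nH]c2ccccc12
F2 | step 3 | ethyl 3-{3-[2-(tert-butyldiphenylsilyloxy)ethyl]-1H-indol-2-yl}-3-(1H-indol-3-yl)-2-oxopropanoate (racemic) | CCOC(=O)C(=O)C(c1c[nH]c2ccccc12)c1[nH]c2ccccc2c1CCO[Si](c1ccccc1)(c1ccccc1)C(C)(C)C
F3 | step 3 | ethyl (2S,3S)-3-{3-[2-(tert-butyldiphenylsilyloxy)ethyl]-1H-indol-2-yl}-2-hydroxy-3-(1H-indol-3-yl)propanoate | CC(C)(C)[Si](c1ccccc1)(c1ccccc1)OCCc1c([C@H](c2c[nH]c3ccccc23)[C@H](O)C(=O)OCC)[nH]c2ccccc12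
F4 | step 1 | tert-butyl 3-formyl-1H-indole-1-carboxylate | O=Cc1cn(C(=O)OC(C)(C)C)c2ccccc12
F5 | step 1 | tert-butyl 3-(1,3,4,9-tetrahydropyrano[3,4-b]indol-1-yl)-1H-indole-1-carboxylate (racemic) | CC(C)(C)OC(=O)n1cc(C2OCCc3c2[nH]c2ccccc32)c2ccccc12
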